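**Retrosynthetic overview**
- The C6 angelate is added last; the 1,10-cis-oxirane comes from reagent-controlled epoxidation of a (Z)-C1=C10 cyclodecene.
- The 10-membered ring is closed by ring-closing metathesis (C1=C10) on a diene that already carries the trans-γ-lactone and the C11 angelate.
- The γ-lactone forms when the C8 carbinol (set by Brown methallylboration) opens a Seebach dioxolanone; C11 comes from L-lactic acid.
- The C6–C7 bond and both stereocentres come from a proposed D-proline cross-aldol between the dioxolanone acetaldehyde and a Sharpless-derived epoxy aldehyde (C4, C5).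
- Ring order: 4,5-oxirane, then dioxolanone (temporary), then γ-lactone, then cyclodecene, then 1,10-oxirane.

Assumption: atom labels C1–C15 follow germacrane numbering of the target (C12 lactone carbonyl, C13 methyl on C11, C14 methyl on C10, C15 methyl on C4), and all named reagents are purchased.

**Step 1**
Reactants: 1 hex-5-en-1-yne
Product: 3 (2E)-3-methylhepta-2,6-dien-1-ol, via alkenylalane 2 (not isolated)
Conditions: AlMe3 (2 equiv), Cp2ZrCl2 (0.25 equiv), CH2Cl2, 0 °C to rt; then (CH2O)n, THF, 0 °C to rt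
Reagents that add atoms: trimethylaluminium, C[Al](C)C; paraformaldehyde (CH2O unit), C=O
Why: Negishi zirconium-catalysed carboalumination adds Me–Al syn across the terminal alkyne with methyl on the internal carbon (the alkene is inert), and hydroxymethylation of the alkenylalane with retention gives the E allylic alcohol.

**Step 2**
Reactants: 3 (2E)-3-methylhepta-2,6-dien-1-ol
Product: 4 [(2S,3S)-3-(but-3-en-1-yl)-3-methyloxiran-2-yl]methanol
Conditions: Ti(OiPr)4 (0.1 equiv), L-(+)-diisopropyl tartrate (0.12 equiv), tBuOOH (2 equiv), 4 Å molecular sieves, CH2Cl2, −20 °C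
Reagents that add atoms: tert-butyl hydroperoxide, CC(C)(C)OO
Why: Sharpless asymmetric epoxidation of the E allylic alcohol with the L-(+)-tartrate gives the (2S,3S)-epoxide (C5 and C4 of the target) and leaves the isolated terminal alkene untouched.

**Step 3**
Reactants: 4 [(2S,3S)-3-(but-3-en-1-yl)-3-methyloxiran-2-yl]methanol
Product: 5 (2R,3S)-3-(but-3-en-1-yl)-3-methyloxirane-2-carbaldehyde
Conditions: TEMPO (0.1 equiv), PhI(OAc)2 (1.1 equiv), CH2Cl2, rt
Reagents that add atoms: none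
Why: The TEMPO/PhI(OAc)2 oxidation (oxoammonium-mediated) stops at the aldehyde under near-neutral conditions that neither open the oxirane nor epimerise C5.

**Step 4**
Reactants: 6 (S)-lactic acid
Product: 7 (2S,5S)-2-tert-butyl-5-methyl-1,3-dioxolan-4-one
Conditions: pivalaldehyde, TsOH·H2O (cat.), H2SO4 (cat.), pentane, reflux, Dean–Stark; recrystallised at −78 °C
Reagents that add atoms: pivalaldehyde, CC(C)(C)C=O
Why: Seebach acetalisation gives the cis-dioxolanone as the major isomer (purified by crystallisation), which stores the lactate chirality in the acetal carbon.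

**Step 5**
Reactants: 7 (2S,5S)-2-tert-butyl-5-methyl-1,3-dioxolan-4-one
Product: 9 (2S,5R)-2-tert-butyl-5-methyl-5-(prop-2-en-1-yl)-1,3-dioxolan-4-one, via lithium enolate 8 (not isolated)
Conditions: LiN(iPr)2 (1.05 equiv), THF, −78 °C; allyl bromide, −78 to −30 °C; aq NH4Cl
Reagents that add atoms: allyl bromide, C=CCBr
Why: In this Seebach self-regeneration of stereocentres the planar enolate is allylated anti to the tert-butyl group, which makes C11 quaternary with the configuration required in the target.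

**Step 6**
Reactants: 9 (2S,5R)-2-tert-butyl-5-methyl-5-(prop-2-en-1-yl)-1,3-dioxolan-4-one
Product: 10 2-[(2S,4R)-2-tert-butyl-4-methyl-5-oxo-1,3-dioxolan-4-yl]acetaldehyde
Conditions: O3, CH2Cl2, −78 °C; PPh3, −78 °C to rt
Reagents that add atoms: ozone, [O-][O+]=O
Why: Ozonolysis with reductive work-up cleaves the terminal alkene to the aldehyde (future C8) without touching the dioxolanone or C11.

**Step 7**
Reactants: 10 2-[(2S,4R)-2-tert-butyl-4-methyl-5-oxo-1,3-dioxolan-4-yl]acetaldehyde; 5 (2R,3S)-3-(but-3-en-1-yl)-3-methyloxirane-2-carbaldehyde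
Product: 11 (2S,3S)-3-[(2S,3S)-3-(but-3-en-1-yl)-3-methyloxiran-2-yl]-2-[(2S,4R)-2-tert-butyl-4-methyl-5-oxo-1,3-dioxolan-4-yl]-3-hydroxypropanal
Conditions: D-proline (20 mol%), DMF, 4 °C; 10 added by syringe pump over 24 h to 5 (1.5 equiv)
Reagents that add atoms: none
Why: Proposed new method: a D-proline-catalysed direct cross-aldol in which a β-quaternary, dioxolanone-bearing acetaldehyde is the enamine donor and a trisubstituted α,β-epoxy aldehyde is the acceptor, a pairing not yet demonstrated; only 10 can form an enamine (the α-carbon of 5 is an oxirane carbon), its E-enamine adds through the hydrogen-bonded Houk–List chair to the Si face of 5, which is also the face favoured by the Cornforth/polar Felkin–Anh preference of the epoxy aldehyde (new C6–O anti to the C5–O bond), so catalyst and substrate control are matched and give the 6,7-anti, 5,6-anti adduct with C6 (S) and C7 (S), while slow addition of 10 to excess 5 suppresses donor self-aldol; the closest known reaction type is the proline-catalysed direct cross-aldol between two different aldehydes (enamine catalysis).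

**Step 8**
Reactants: 11 (2S,3S)-3-[(2S,3S)-3-(but-3-en-1-yl)-3-methyloxiran-2-yl]-2-[(2S,4R)-2-tert-butyl-4-methyl-5-oxo-1,3-dioxolan-4-yl]-3-hydroxypropanal
Product: 12 (2S,3S)-3-[(2S,3S)-3-(but-3-en-1-yl)-3-methyloxiran-2-yl]-2-[(2S,4R)-2-tert-butyl-4-methyl-5-oxo-1,3-dioxolan-4-yl]-3-[(tert-butyldimethylsilyl)oxy]propanal
Conditions: TBSOTf (1.3 equiv), 2,6-lutidine (2.5 equiv), CH2Cl2, −78 °C
Reagents that add atoms: tert-butyldimethylsilyl triflate, CC(C)(C)[Si](C)(C)OS(=O)(=O)C(F)(F)F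
Why: Low-temperature silylation caps the C6 hydroxyl before it can lactonise onto the dioxolanone or undergo retro-aldol, and the buffered conditions spare the oxirane and the C7 stereocentre.

**Step 9**
Reactants: 12 (2S,3S)-3-[(2S,3S)-3-(but-3-en-1-yl)-3-methyloxiran-2-yl]-2-[(2S,4R)-2-tert-butyl-4-methyl-5-oxo-1,3-dioxolan-4-yl]-3-[(tert-butyldimethylsilyl)oxy]propanal
Product: 13 (2S,5R)-5-{(1S,2S,3R)-1-[(2S,3S)-3-(but-3-en-1-yl)-3-methyloxiran-2-yl]-1-[(tert-butyldimethylsilyl)oxy]-3-hydroxy-5-methylhex-5-en-2-yl}-2-tert-butyl-5-methyl-1,3-dioxolan-4-one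
Conditions: (+)-Ipc2BOMe (from (−)-α-pinene, 1.5 equiv), CH2=C(CH3)CH2MgCl (1.4 equiv), Et2O, −78 °C to rt; then 12, −78 °C; pH 7 NaH2PO4/Na2HPO4 buffer, MeOH, 30% H2O2, 0 °C
Reagents that add atoms: methallylmagnesium chloride, CC(=C)C[Mg]Cl
Why: Brown methallylboration through a chair transition state is reagent-controlled and delivers the 2-methylallyl group to the Re face of the aldehyde, setting C8 as R (7,8-syn, 6,8-anti) under non-basic conditions that leave the oxirane and dioxolanone intact.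

**Step 10**
Reactants: 13 (2S,5R)-5-{(1S,2S,3R)-1-[(2S,3S)-3-(but-3-en-1-yl)-3-methyloxiran-2-yl]-1-[(tert-butyldimethylsilyl)oxy]-3-hydroxy-5-methylhex-5-en-2-yl}-2-tert-butyl-5-methyl-1,3-dioxolan-4-one
Product: 14 (3R,4S,5R)-4-{(S)-[(2S,3S)-3-(but-3-en-1-yl)-3-methyloxiran-2-yl][(tert-butyldimethylsilyl)oxy]methyl}-3-hydroxy-3-methyl-5-(2-methylprop-2-en-1-yl)oxolan-2-one
Conditions: DBU (0.2 equiv), CH2Cl2, rt
Reagents that add atoms: none
Why: Base-catalysed transacylation (lactonisation) lets the C8 hydroxyl open the activated dioxolanone carbonyl in a 5-exo closure and the hemiacetal loses pivalaldehyde, giving the trans-fused γ-lactone with a free C11 hydroxyl without touching any stereocentre.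

**Step 11**
Reactants: 14 (3R,4S,5R)-4-{(S)-[(2S,3S)-3-(but-3-en-1-yl)-3-methyloxiran-2-yl][(tert-butyldimethylsilyl)oxy]methyl}-3-hydroxy-3-methyl-5-(2-methylprop-2-en-1-yl)oxolan-2-one
Product: 16 (3R,4S,5R)-4-{(S)-[(2S,3S)-3-(but-3-en-1-yl)-3-methyloxiran-2-yl][(tert-butyldimethylsilyl)oxy]methyl}-3-methyl-5-(2-methylprop-2-en-1-yl)-2-oxooxolan-3-yl (2Z)-2-methylbut-2-enoate, via lithium alkoxide 15 (not isolated)
Conditions: LiN(SiMe3)2 (1.1 equiv), THF, −78 °C; angelic anhydride (1.5 equiv), −78 to 0 °C; aq NH4Cl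
Reagents that add atoms: angelic anhydride, C/C=C(/C)C(=O)OC(=O)/C(C)=C\C
Why: Alkoxide acylation with the anhydride at low temperature esterifies the hindered tertiary C11 hydroxyl without a nucleophilic catalyst, so the Z geometry of the angelate is kept, and C11 has no enolisable hydrogen.

**Step 12**
Reactants: 16 (3R,4S,5R)-4-{(S)-[(2S,3S)-3-(but-3-en-1-yl)-3-methyloxiran-2-yl][(tert-butyldimethylsilyl)oxy]methyl}-3-methyl-5-(2-methylprop-2-en-1-yl)-2-oxooxolan-3-yl (2Z)-2-methylbut-2-enoate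
Product: 17 (1(10)Z,4S,5S,6S,7S,8R,11R)-11-[(2Z)-2-methylbut-2-enoyloxy]-6-[(tert-butyldimethylsilyl)oxy]-4,5-epoxygermacr-1(10)-en-12,8-olide
Conditions: second-generation Grubbs catalyst RuCl2(=CHPh)(H2IMes)(PCy3) (10 mol%), toluene (1 mM), 80 °C
Reagents that add atoms: none
Why: In this ring-closing metathesis the ruthenium carbene loads on the monosubstituted C1 alkene and closes onto the 1,1-disubstituted C10 alkene at high dilution, the 10-membered ring favouring the less strained Z trisubstituted olefin, while the electron-poor trisubstituted angelate is inert.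

**Step 13**
Reactants: 17 (1(10)Z,4S,5S,6S,7S,8R,11R)-11-[(2Z)-2-methylbut-2-enoyloxy]-6-[(tert-butyldimethylsilyl)oxy]-4,5-epoxygermacr-1(10)-en-12,8-olide
Product: 18 (1R,4S,5S,6S,7S,8R,10S,11R)-11-[(2Z)-2-methylbut-2-enoyloxy]-6-[(tert-butyldimethylsilyl)oxy]-1,10:4,5-diepoxygermacran-12,8-olide
Conditions: D-fructose-derived Shi ketone (0.3 equiv), Oxone (2KHSO5·KHSO4·K2SO4), K2CO3, Bu4NHSO4 (cat.), MeCN/dimethoxymethane/aq Na2B4O7 buffer, 0 °C
Reagents that add atoms: potassium peroxymonosulfate KHSO5 (from Oxone), [K+].[O-]S(=O)(=O)OO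
Why: Shi epoxidation transfers oxygen from the chiral dioxirane through the spiro transition state preferred for trisubstituted olefins, which predicts the (1R,10S) cis-oxirane from the Z olefin, and the electron-poor angelate does not react.

**Step 14**
Reactants: 18 (1R,4S,5S,6S,7S,8R,10S,11R)-11-[(2Z)-2-methylbut-2-enoyloxy]-6-[(tert-butyldimethylsilyl)oxy]-1,10:4,5-diepoxygermacran-12,8-olide
Product: 19 (1R,4S,5S,6S,7R,8R,10S,11R)-6-hydroxy-11-[(2Z)-2-methylbut-2-enoyloxy]-1,10:4,5-diepoxygermacran-12,8-olide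
Conditions: HF·pyridine, pyridine, THF, 0 °C to rt
Reagents that add atoms: none
Why: Pyridine-buffered fluoride desilylation frees the C6 hydroxyl under mildly acidic conditions that avoid alkoxide formation, so there is no acyl migration, translactonisation or Payne rearrangement, and trisubstituted oxiranes tolerate it (the C7 descriptor changes only through CIP priorities).

**Step 15**
Reactants: 19 (1R,4S,5S,6S,7R,8R,10S,11R)-6-hydroxy-11-[(2Z)-2-methylbut-2-enoyloxy]-1,10:4,5-diepoxygermacran-12,8-olide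
Product: 20 (1R,4S,5S,6S,7S,8R,10S,11R)-6,11-bis[(2Z)-2-methylbut-2-enoyloxy]-1,10:4,5-diepoxygermacran-12,8-olide
Conditions: angelic acid (4 equiv), 2,4,6-trichlorobenzoyl chloride (4 equiv), Et3N (5 equiv), toluene, rt, 2 h; then 19, 80 °C
Reagents that add atoms: angelic acid, C/C=C(/C)C(=O)O
Why: Yamaguchi esterification with the preformed mixed anhydride acylates the hindered secondary C6 hydroxyl without a nucleophilic catalyst, which keeps the angelate Z and avoids the alkoxide chemistry that would threaten the lactone and oxiranes.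

**Compound list**
1 | hex-5-en-1-yne | C#CCCC=C | starting material
2 | dimethyl[(1E)-2-methylhexa-1,5-dien-1-yl]alane | C=CCC/C(C)=C/[Al](C)C | intermediate
3 | (2E)-3-methylhepta-2,6-dien-1-ol | C=CCC/C(C)=C/CO | intermediate
4 | [(2S,3S)-3-(but-3-en-1-yl)-3-methyloxiran-2-yl]methanol | C=CCC[C@]1(C)O[C@H]1CO | intermediate
5 | (2R,3S)-3-(but-3-en-1-yl)-3-methyloxirane-2-carbaldehyde | C=CCC[C@]1(C)O[C@H]1C=O | intermediate
6 | (S)-lactic acid | C[C@H](O)C(=O)O | starting material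
7 | (2S,5S)-2-tert-butyl-5-methyl-1,3-dioxolan-4-one | C[C@@H]1O[C@H](C(C)(C)C)OC1=O | intermediate
8 | lithium (2S)-2-tert-butyl-5-methyl-1,3-dioxol-4-olate (lithium enolate of 7) | CC1=C([O-])O[C@@H](C(C)(C)C)O1.[Li+] | intermediate
9 | (2S,5R)-2-tert-butyl-5-methyl-5-(prop-2-en-1-yl)-1,3-dioxolan-4-one | C[C@]1(CC=C)O[C@H](C(C)(C)C)OC1=O | intermediate
10 | 2-[(2S,4R)-2-tert-butyl-4-methyl-5-oxo-1,3-dioxolan-4-yl]acetaldehyde | C[C@]1(CC=O)O[C@H](C(C)(C)C)OC1=O | intermediate
11 | (2S,3S)-3-[(2S,3S)-3-(but-3-en-1-yl)-3-methyloxiran-2-yl]-2-[(2S,4R)-2-tert-butyl-4-methyl-5-oxo-1,3-dioxolan-4-yl]-3-hydroxypropanal | O=C[C@@H]([C@H](O)[C@@H]1O[C@@]1(C)CCC=C)[C@@]2(C)O[C@H](C(C)(C)C)OC2=O | intermediate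
12 | (2S,3S)-3-[(2S,3S)-3-(but-3-en-1-yl)-3-methyloxiran-2-yl]-2-[(2S,4R)-2-tert-butyl-4-methyl-5-oxo-1,3-dioxolan-4-yl]-3-[(tert-butyldimethylsilyl)oxy]propanal | O=C[C@@H]([C@H](O[Si](C)(C)C(C)(C)C)[C@@H]1O[C@@]1(C)CCC=C)[C@@]2(C)O[C@H](C(C)(C)C)OC2=O | intermediate
13 | (2S,5R)-5-{(1S,2S,3R)-1-[(2S,3S)-3-(but-3-en-1-yl)-3-methyloxiran-2-yl]-1-[(tert-butyldimethylsilyl)oxy]-3-hydroxy-5-methylhex-5-en-2-yl}-2-tert-butyl-5-methyl-1,3-dioxolan-4-one | CC(=C)C[C@@H](O)[C@@H]([C@H](O[Si](C)(C)C(C)(C)C)[C@@H]1O[C@@]1(C)CCC=C)[C@@]2(C)O[C@H](C(C)(C)C)OC2=O | intermediate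
14 | (3R,4S,5R)-4-{(S)-[(2S,3S)-3-(but-3-en-1-yl)-3-methyloxiran-2-yl][(tert-butyldimethylsilyl)oxy]methyl}-3-hydroxy-3-methyl-5-(2-methylprop-2-en-1-yl)oxolan-2-one | CC(=C)C[C@H]1OC(=O)[C@](C)(O)[C@@H]1[C@H](O[Si](C)(C)C(C)(C)C)[C@@H]2O[C@@]2(C)CCC=C | intermediate
15 | lithium alkoxide of 14 (C11–OLi) | [Li+].CC(=C)C[C@H]1OC(=O)[C@](C)([O-])[C@@H]1[C@H](O[Si](C)(C)C(C)(C)C)[C@@H]2O[C@@]2(C)CCC=C | intermediate
16 | (3R,4S,5R)-4-{(S)-[(2S,3S)-3-(but-3-en-1-yl)-3-methyloxiran-2-yl][(tert-butyldimethylsilyl)oxy]methyl}-3-methyl-5-(2-methylprop-2-en-1-yl)-2-oxooxolan-3-yl (2Z)-2-methylbut-2-enoate | CC(=C)C[C@H]1OC(=O)[C@](C)(OC(=O)/C(C)=C\C)[C@@H]1[C@H](O[Si](C)(C)C(C)(C)C)[C@@H]2O[C@@]2(C)CCC=C | intermediate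
17 | (1(10)Z,4S,5S,6S,7S,8R,11R)-11-[(2Z)-2-methylbut-2-enoyloxy]-6-[(tert-butyldimethylsilyl)oxy]-4,5-epoxygermacr-1(10)-en-12,8-olide | CC(C)(C)[Si](C)(C)O[C@H]1[C@@H]2[C@@H](C/C(C)=C\CC[C@]3(C)O[C@@H]13)OC(=O)[C@]2(C)OC(=O)/C(C)=C\C | intermediate
18 | (1R,4S,5S,6S,7S,8R,10S,11R)-11-[(2Z)-2-methylbut-2-enoyloxy]-6-[(tert-butyldimethylsilyl)oxy]-1,10:4,5-diepoxygermacran-12,8-olide | CC(C)(C)[Si](C)(C)O[C@H]1[C@@H]2[C@@H](C[C@]3(C)O[C@@H]3CC[C@]3(C)O[C@@H]13)OC(=O)[C@]2(C)OC(=O)/C(C)=C\C | intermediate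
19 | (1R,4S,5S,6S,7R,8R,10S,11R)-6-hydroxy-11-[(2Z)-2-methylbut-2-enoyloxy]-1,10:4,5-diepoxygermacran-12,8-olide | O[C@H]1[C@@H]2[C@@H](C[C@]3(C)O[C@@H]3CC[C@]3(C)O[C@@H]13)OC(=O)[C@]2(C)OC(=O)/C(C)=C\C | intermediate
20 | (1R,4S,5S,6S,7S,8R,10S,11R)-6,11-bis[(2Z)-2-methylbut-2-enoyloxy]-1,10:4,5-diepoxygermacran-12,8-olide (CNP0219924.1) | C/C=C(/C)C(=O)O[C@H]1[C@@H]2[C@@H](C[C@]3(C)O[C@@H]3CC[C@]3(C)O[C@@H]13)OC(=O)[C@]2(C)OC(=O)/C(C)=C\C | target

**Totals**
Total step count: 15.
Longest linear sequence: 12 steps (steps 1–3 or steps 4–6, then steps 7–15).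

**Three steps most likely to fail**

Step 7 (the proposed cross-aldol). The risks are slow enamine formation from the β-quaternary donor, β-elimination of the dioxolanone oxygen, and an unfavourable donor-face match. The fallback sets out from 10 and comes back at 12, using only known chemistry. Pinnick oxidation of 10 (NaClO2, NaH2PO4, 2-methylbut-2-ene, tBuOH/H2O) gives the carboxylic acid F1, and EDC/DMAP coupling with ethanethiol gives the S-ethyl thioester F2. Enolisation with Cy2BCl/Et3N (Et2O, −78 °C, E enol borinate) and addition of epoxy aldehyde 5 gives the anti aldol thioester F3 through a Zimmerman–Traxler chair on the Cornforth-preferred face of 5. TBSOTf/2,6-lutidine gives the silyl ether F4, and Fukuyama reduction (Et3SiH, Pd/C, acetone, rt) of the thioester delivers aldehyde 12.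

Step 12 (metathesis to a 10-membered ring with a trisubstituted olefin). The risks are oligomerisation and a strained transition state imposed by the trans-lactone and the C11 ester. The fallback sets out from 13 and comes back at 17, and it reverses the order of ring formation. The open-chain alcohol 13 is cyclised with the second-generation Grubbs catalyst RuCl2(=CHPh)(H2IMes)(PCy3) at high dilution to the hydroxy cyclodecene F5. DBU then closes the lactone to the macrocyclic hydroxy lactone F6, and LiN(SiMe3)2 followed by angelic anhydride gives 17.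

Step 13 (face selectivity of the epoxidation on the macrocycle). The risk is that the ring conformation exposes only the β face and overrides the chiral ketone. The fallback sets out from 17 and comes back at 18 through a halohydrin, which places the oxygen on the face opposite to the one the electrophile attacks. NBS in THF/H2O (0 °C) forms the bromonium ion on the exposed face and water opens it at the tertiary carbon C10 to give the bromohydrin F7. K2CO3 in MeCN then closes the oxirane by backside displacement of bromide at C1 to give 18.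

**Further compounds**
F1 | step 7 | 2-[(2S,4R)-2-tert-butyl-4-methyl-5-oxo-1,3-dioxolan-4-yl]acetic acid | C[C@]1(CC(=O)O)O[C@H](C(C)(C)C)OC1=O
F2 | step 7 | S-ethyl 2-[(2S,4R)-2-tert-butyl-4-methyl-5-oxo-1,3-dioxolan-4-yl]ethanethioate | C[C@]1(CC(=O)SCC)O[C@H](C(C)(C)C)OC1=O
F3 | step 7 | S-ethyl (2S,3S)-3-[(2S,3S)-3-(but-3-en-1-yl)-3-methyloxiran-2-yl]-2-[(2S,4R)-2-tert-butyl-4-methyl-5-oxo-1,3-dioxolan-4-yl]-3-hydroxypropanethioate | CCSC(=O)[C@@H]([C@H](O)[C@@H]1O[C@@]1(C)CCC=C)[C@@]2(C)O[C@H](C(C)(C)C)OC2=O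
F4 | step 7 | S-ethyl (2S,3S)-3-[(2S,3S)-3-(but-3-en-1-yl)-3-methyloxiran-2-yl]-2-[(2S,4R)-2-tert-butyl-4-methyl-5-oxo-1,3-dioxolan-4-yl]-3-[(tert-butyldimethylsilyl)oxy]propanethioate | CCSC(=O)[C@@H]([C@H](O[Si](C)(C)C(C)(C)C)[C@@H]1O[C@@]1(C)CCC=C)[C@@]2(C)O[C@H](C(C)(C)C)OC2=O
F5 | step 12 | (1(10)Z,4S,5S,6S,7S,8R)-6-[(tert-butyldimethylsilyl)oxy]-8-hydroxy-4,5-epoxy-4,10-dimethyl-7-[(2S,4R)-2-tert-butyl-4-methyl-5-oxo-1,3-dioxolan-4-yl]cyclodec-1(10)-ene (germacrane ring numbering) | CC(C)(C)[Si](C)(C)O[C@H]1[C@H]([C@H](O)C/C(C)=C\CC[C@]2(C)O[C@@H]12)[C@@]3(C)O[C@H](C(C)(C)C)OC3=O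
F6 | step 12 | (1(10)Z,4S,5S,6S,7S,8R,11R)-6-[(tert-butyldimethylsilyl)oxy]-11-hydroxy-4,5-epoxygermacr-1(10)-en-12,8-olide | CC(C)(C)[Si](C)(C)O[C@H]1[C@@H]2[C@@H](C/C(C)=C\CC[C@]3(C)O[C@@H]13)OC(=O)[C@]2(C)O
F7 | step 13 | (1S,4S,5S,6S,7S,8R,10S,11R)-1-bromo-10-hydroxy-11-[(2Z)-2-methylbut-2-enoyloxy]-6-[(tert-butyldimethylsilyl)oxy]-4,5-epoxygermacran-12,8-olide | CC(C)(C)[Si](C)(C)O[C@H]1[C@@H]2[C@@H](C[C@](C)(O)[C@@H](Br)CC[C@]3(C)O[C@@H]13)OC(=O)[C@]2(C)OC(=O)/C(C)=C\C
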